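**Plan**

- Numbering used below: decalin C1 (bears the CMe2OH carbon), C4 (CH–CH3), C4a=C5 (alkene), C6 (quaternary), C8a (ring-fusion CH); benzylic carbon C1'. Ring A = C4a, C5, C6, C7, C8, C8a; ring B = C1, C2, C3, C4, C4a, C8a.
- Cuts, in retrosynthetic order: the two aryl–CHO bonds and three O–CH3 bonds; the two C–CH3 bonds of CMe2OH (back to an ester); the C4a=C5 alkene (back to a C5 ketone); C4a–C4, which closes ring B; C1–C2 and C8a–C1 (a malonate unit); C6–CH3; C6–C1'.
- Forward: ring A is a cyclohexenone from the start. C1'–C6, then C6–CH3, then C8a–C1 are joined; ring B is then closed between C4a and C4; ketone, ester and arene are adjusted last.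
- Stereochemistry: C1' from a Corey–Bakshi–Shibata reduction, carried through a Cr(CO)3-stabilised benzylic cation with retention; C6 from 1,3-allylic-strain-controlled methylation next to C1'; C8a from a Michael addition in which catalyst and substrate bias should agree; C4 from (S)-butane-1,3-diol by SN2 inversion; C1 by equilibration to the equatorial ester.
- Enabling feature: C5 lies between the quaternary C6 and the ring-fusion carbon C4a, so a C5 ketone can enolise only toward C4a, and C4 (one H, one CH3) can be delivered as a secondary sulfonate of fixed configuration; the same ketone later gives the C4a=C5 alkene through its only possible enol triflate.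

Key step: step 9

Assumption: the bimetallic catalyst of step 8 is taken to induce in the same sense as with cyclohex-2-enone, so the (S)-binaphthoxide complex is used; CIP labels at C1', C6 and C8a change between intermediates only because substituent priorities change, the spatial arrangement being the one in the SMILES.

**Route**

Step 1
Reactants: 1 1,3,5-trimethoxybenzene; 2 3-methylbutanoic acid
Product: 3 3-methyl-1-(2,4,6-trimethoxyphenyl)butan-1-one
Conditions: (CF3CO)2O, CH2Cl2, 0 °C to rt
Reagents that add atoms: none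
Why: Friedel–Crafts acylation of the strongly activated arene by the mixed trifluoroacetic anhydride of 2 should stop after one acylation because the ketone deactivates the ring.

Step 2
Reactants: 3 3-methyl-1-(2,4,6-trimethoxyphenyl)butan-1-one
Product: 4 (1R)-3-methyl-1-(2,4,6-trimethoxyphenyl)butan-1-ol
Conditions: (S)-1-methyl-3,3-diphenyltetrahydropyrrolo[1,2-c][1,3,2]oxazaborole ((S)-Me-CBS, 10 mol %), BH3·SMe2, THF, −20 °C; MeOH
Reagents that add atoms: none
Why: Corey–Bakshi–Shibata reduction, in which the oxazaborolidine–borane complex should deliver hydride to the ketone face that puts the bulky aryl group in the large-group position, giving the (R)-carbinol.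

Step 3
Reactants: 4 (1R)-3-methyl-1-(2,4,6-trimethoxyphenyl)butan-1-ol; 5 tricarbonyl(η6-naphthalene)chromium, Cr(CO)3(η6-C10H8)
Product: 6 tricarbonyl[η6-(1R)-3-methyl-1-(2,4,6-trimethoxyphenyl)butan-1-ol]chromium
Conditions: THF, 70 °C, sealed tube, dark
Reagents that add atoms: none
Why: Arene exchange from the labile naphthalene complex onto the more electron-rich arene; the two ring faces are equivalent by rotation about the aryl–carbinol bond, so a single complex should form and the carbinol centre is untouched.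

Step 4
Reactants: 6 tricarbonyl[η6-(1R)-3-methyl-1-(2,4,6-trimethoxyphenyl)butan-1-ol]chromium
Product: 7 tricarbonyl[η6-(1R)-3-methyl-1-(2,4,6-trimethoxyphenyl)butyl acetate]chromium
Conditions: Ac2O, pyridine, DMAP (cat.), 0 °C
Reagents that add atoms: acetic anhydride, CC(=O)OC(C)=O
Why: Base-catalysed O-acylation of a secondary alcohol; the electron-withdrawing Cr(CO)3 unit should keep the benzylic acetate from ionising, and only the O–H bond is changed.

Step 5
Reactants: 8 (3S)-butane-1,3-diol
Product: 9 (3S)-butane-1,3-diyl bis(4-methylbenzenesulfonate)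
Conditions: TsCl (2.2 equiv), Et3N, DMAP (cat.), CH2Cl2, 0 °C
Reagents that add atoms: 4-methylbenzenesulfonyl chloride, Cc1ccc(cc1)S(=O)(=O)Cl
Why: Sulfonylation of both hydroxyl groups forms O–S bonds only, so the stereocentre keeps its configuration.

Step 6
Reactants: 7 tricarbonyl[η6-(1R)-3-methyl-1-(2,4,6-trimethoxyphenyl)butyl acetate]chromium; 10 2-(trimethylsilyloxy)cyclohexa-1,3-diene
Product: 12 6-[(1S)-3-methyl-1-(2,4,6-trimethoxyphenyl)butyl]cyclohex-2-en-1-one (both C6 epimers), via chromium-complexed enone 11 (not isolated)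
Conditions: Me3SiOTf (0.2 equiv), CH2Cl2, −78 to −40 °C; then air, hν, Et2O, rt
Reagents that add atoms: none
Why: Mukaiyama-type SN1 alkylation of a silyl enol ether by a chromium-stabilised benzylic cation, in which acetate leaves anti to chromium and the terminal enol-ether carbon adds anti to chromium before the cation rotates, so C1' should form with overall retention; air and light then release the arene, and the C6 epimer mixture is erased in step 7.

Step 7
Reactants: 12 6-[(1S)-3-methyl-1-(2,4,6-trimethoxyphenyl)butyl]cyclohex-2-en-1-one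
Product: 13 (6R)-6-methyl-6-[(1R)-3-methyl-1-(2,4,6-trimethoxyphenyl)butyl]cyclohex-2-en-1-one
Conditions: LiN(iPr)2, THF, −78 °C; MeI, −78 to −20 °C
Reagents that add atoms: iodomethane, CI
Why: Kinetic alpha-prime deprotonation gives the cross-conjugated lithium dienolate, whose alkylation should be controlled by 1,3-allylic strain: with the benzylic hydrogen eclipsing the enolate C–O bond, iodomethane approaches the face opposite the aryl group and sets the quaternary centre in the target's relation to C1'.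

Step 8
Reactants: 13 (6R)-6-methyl-6-[(1R)-3-methyl-1-(2,4,6-trimethoxyphenyl)butyl]cyclohex-2-en-1-one; 14 dimethyl malonate
Product: 15 dimethyl 2-[(1S,4R)-4-methyl-4-[(1R)-3-methyl-1-(2,4,6-trimethoxyphenyl)butyl]-3-oxocyclohexyl]propanedioate
Conditions: LiAl[(S)-binaphthoxide]2 (10 mol %, from LiAlH4 and (S)-1,1'-bi-2-naphthol), KOt-Bu (9 mol %), 4 Å molecular sieves, THF, rt
Reagents that add atoms: none
Why: Catalytic asymmetric Michael addition of a malonate to a cyclic enone under Lewis acid/Brønsted base bimetallic catalysis; the malonate should enter the C8a face opposite the bulky benzylic substituent on C6, the sense the (S)-catalyst also favours, placing the new substituent cis to the C6 methyl.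

Step 9
Reactants: 15 dimethyl 2-[(1S,4R)-4-methyl-4-[(1R)-3-methyl-1-(2,4,6-trimethoxyphenyl)butyl]-3-oxocyclohexyl]propanedioate; 9 (3S)-butane-1,3-diyl bis(4-methylbenzenesulfonate)
Product: 17 dimethyl (4R,4aS,6R,8aS)-4,6-dimethyl-6-[(1R)-3-methyl-1-(2,4,6-trimethoxyphenyl)butyl]-5-oxooctahydronaphthalene-1,1(2H)-dicarboxylate (cis-fused), via malonate tosylate 16 (not isolated)
Conditions: NaH (1.0 equiv), DMF, 0 °C; 9, 0 to 40 °C; then KOt-Bu (1.1 equiv), THF, −20 °C to rt
Reagents that add atoms: none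
Why: NaH removes only the malonate C–H of 15, and this carbanion displaces the primary tosylate of 9 to give 16; KOt-Bu then forms the ketone enolate, which can only lie between C5 and C4a because C6 is quaternary, and C4a attacks C4 from the side opposite the secondary tosylate. The closest known reaction type is the base-mediated annulation of a ketone carrying a tethered sulfonate by intramolecular enolate C-alkylation. Ring B closes in a 6-(enolexo)-exo-tet mode through a chair transition state with the C4 methyl pseudo-equatorial. C4 is set by inversion of the (S)-sulfonate carbon taken from (S)-butane-1,3-diol, which puts the methyl cis to H-8a; C4a forms cis-fused because the tether on C8a reaches the enolate carbon only from its own face, and it is made trigonal in step 10. The step needs the primary tosylate to react before the secondary one (intrinsic SN2 rate difference, no iodide added so the secondary centre is not scrambled), C- over O-alkylation (O-attack would give an eight-membered enol ether) and ring closure faster than retro-Michael loss of the malonate (one equivalent of base, low temperature, prompt quench).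

Step 10
Reactants: 17 dimethyl (4R,4aS,6R,8aS)-4,6-dimethyl-6-[(1R)-3-methyl-1-(2,4,6-trimethoxyphenyl)butyl]-5-oxooctahydronaphthalene-1,1(2H)-dicarboxylate
Product: 18 dimethyl (4R,6R,8aS)-4,6-dimethyl-6-[(1S)-3-methyl-1-(2,4,6-trimethoxyphenyl)butyl]-5-{[(trifluoromethyl)sulfonyl]oxy}-3,4,6,7,8,8a-hexahydronaphthalene-1,1(2H)-dicarboxylate
Conditions: KN(SiMe3)2, THF, −78 °C; PhNTf2, −78 to 0 °C
Reagents that add atoms: N-phenylbis(trifluoromethanesulfonimide), O=S(=O)(N(c1ccccc1)S(=O)(=O)C(F)(F)F)C(F)(F)F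
Why: Enol triflate formation from the only possible enolate (C6 is quaternary and the gem-diester has no acidic hydrogen), trapped on oxygen by the triflimide; C4a becomes trigonal, so its earlier configuration no longer matters.

Step 11
Reactants: 18 dimethyl (4R,6R,8aS)-4,6-dimethyl-6-[(1S)-3-methyl-1-(2,4,6-trimethoxyphenyl)butyl]-5-{[(trifluoromethyl)sulfonyl]oxy}-3,4,6,7,8,8a-hexahydronaphthalene-1,1(2H)-dicarboxylate
Product: 19 dimethyl (4R,6S,8aS)-4,6-dimethyl-6-[(1S)-3-methyl-1-(2,4,6-trimethoxyphenyl)butyl]-3,4,6,7,8,8a-hexahydronaphthalene-1,1(2H)-dicarboxylate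
Conditions: Pd(OAc)2 (5 mol %), PPh3, HCO2H, Bu3N, DMF, 60 °C
Reagents that add atoms: none
Why: Palladium-catalysed formate reduction of a vinyl triflate (oxidative addition to zerovalent palladium, formate for triflate, loss of CO2, C–H reductive elimination) should leave the alkene exactly at C4a=C5.

Step 12
Reactants: 19 dimethyl (4R,6S,8aS)-4,6-dimethyl-6-[(1S)-3-methyl-1-(2,4,6-trimethoxyphenyl)butyl]-3,4,6,7,8,8a-hexahydronaphthalene-1,1(2H)-dicarboxylate
Product: 21 methyl (1S,4R,6S,8aR)-4,6-dimethyl-6-[(1S)-3-methyl-1-(2,4,6-trimethoxyphenyl)butyl]-1,2,3,4,6,7,8,8a-octahydronaphthalene-1-carboxylate, via epimeric monoester 20 (not isolated)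
Conditions: LiCl, H2O, DMSO, 150 °C; then NaOMe (cat.), MeOH, 50 °C
Reagents that add atoms: none
Why: Krapcho dealkoxycarbonylation (chloride attacks an ester methyl, the carboxylate loses CO2) followed by methoxide equilibration through the ester enolate; trigonal C4a forces the C8a–C8 bond to be equatorial on ring B, so the equatorial ester, trans to that bond, should be the favoured C1 epimer and is the one required, the minor epimer being recycled.

Step 13
Reactants: 21 methyl (1S,4R,6S,8aR)-4,6-dimethyl-6-[(1S)-3-methyl-1-(2,4,6-trimethoxyphenyl)butyl]-1,2,3,4,6,7,8,8a-octahydronaphthalene-1-carboxylate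
Product: 22 2-[(1S,4R,6S,8aR)-4,6-dimethyl-6-[(1S)-3-methyl-1-(2,4,6-trimethoxyphenyl)butyl]-1,2,3,4,6,7,8,8a-octahydronaphthalen-1-yl]propan-2-ol
Conditions: MeLi (3 equiv), THF, −78 to 0 °C; aq. NH4Cl
Reagents that add atoms: methyllithium, [Li]C
Why: Double addition of methyllithium to the ester should give the tertiary alcohol, and C1 is not epimerised if the addition is kept cold.

Step 14
Reactants: 22 2-[(1S,4R,6S,8aR)-4,6-dimethyl-6-[(1S)-3-methyl-1-(2,4,6-trimethoxyphenyl)butyl]-1,2,3,4,6,7,8,8a-octahydronaphthalen-1-yl]propan-2-ol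
Product: 24 5-[(1S)-1-[(2S,4aR,5S,8R)-5-(2-hydroxypropan-2-yl)-2,8-dimethyl-2,3,4,4a,5,6,7,8-octahydronaphthalen-2-yl]-3-methylbutyl]-2,4,6-trimethoxybenzene-1,3-dicarbaldehyde, via lithium aminoalkoxide 23 (not isolated)
Conditions: n-BuLi, TMEDA, THF, 0 °C; DMF, −78 °C; n-BuLi, 0 °C; DMF; aq. NH4Cl
Reagents that add atoms: N,N-dimethylformamide, CN(C)C=O
Why: Directed ortho-metalation, in which each remaining ring hydrogen lies between two methoxy groups and should be lithiated after the tertiary alkoxide has formed, DMF trapping the aryllithium as a lithium aminoalkoxide that masks the first formyl group during the second metalation–formylation.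

Step 15
Reactants: 24 5-[(1S)-1-[(2S,4aR,5S,8R)-5-(2-hydroxypropan-2-yl)-2,8-dimethyl-2,3,4,4a,5,6,7,8-octahydronaphthalen-2-yl]-3-methylbutyl]-2,4,6-trimethoxybenzene-1,3-dicarbaldehyde
Product: 25 5-[(1S)-1-[(2S,4aR,5S,8R)-5-(2-hydroxypropan-2-yl)-2,8-dimethyl-2,3,4,4a,5,6,7,8-octahydronaphthalen-2-yl]-3-methylbutyl]-2,4,6-trihydroxybenzene-1,3-dicarbaldehyde (CNP0200991.2)
Conditions: NaSEt (excess), DMF, 110 °C; then dil. HCl, 0 °C
Reagents that add atoms: none
Why: SN2 demethylation of aryl methyl ethers by thiolate, eased because each phenoxide leaving group is ortho or para to a formyl group, under basic conditions to which the tertiary alcohol and the trisubstituted alkene should be inert.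

**Compound list**

1 | 1,3,5-trimethoxybenzene | COc1cc(OC)cc(OC)c1 | starting material
2 | 3-methylbutanoic acid | CC(C)CC(=O)O | starting material
3 | 3-methyl-1-(2,4,6-trimethoxyphenyl)butan-1-one | CC(C)CC(=O)c1c(OC)cc(OC)cc1OC | intermediate
4 | (1R)-3-methyl-1-(2,4,6-trimethoxyphenyl)butan-1-ol | CC(C)C[C@@H](O)c1c(OC)cc(OC)cc1OC | intermediate
5 | tricarbonyl(η6-naphthalene)chromium | c1ccc2ccccc2c1.[Cr].[C-]#[O+].[C-]#[O+].[C-]#[O+] | starting material
6 | tricarbonyl[η6-(1R)-3-methyl-1-(2,4,6-trimethoxyphenyl)butan-1-ol]chromium | CC(C)C[C@@H](O)c1c(OC)cc(OC)cc1OC.[Cr].[C-]#[O+].[C-]#[O+].[C-]#[O+] | intermediate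
7 | tricarbonyl[η6-(1R)-3-methyl-1-(2,4,6-trimethoxyphenyl)butyl acetate]chromium | CC(C)C[C@@H](OC(C)=O)c1c(OC)cc(OC)cc1OC.[Cr].[C-]#[O+].[C-]#[O+].[C-]#[O+] | intermediate
8 | (3S)-butane-1,3-diol | C[C@H](O)CCO | starting material
9 | (3S)-butane-1,3-diyl bis(4-methylbenzenesulfonate) | Cc1ccc(cc1)S(=O)(=O)OCC[C@H](C)OS(=O)(=O)c1ccc(C)cc1 | intermediate
10 | 2-(trimethylsilyloxy)cyclohexa-1,3-diene | C[Si](C)(C)OC1=CCCC=C1 | starting material
11 | Cr(CO)3 complex (η6 at the trimethoxyphenyl ring) of 12 | CC(C)C[C@H](c1c(OC)cc(OC)cc1OC)C1C(=O)C=CCC1.[Cr].[C-]#[O+].[C-]#[O+].[C-]#[O+] | intermediate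
12 | 6-[(1S)-3-methyl-1-(2,4,6-trimethoxyphenyl)butyl]cyclohex-2-en-1-one, both C6 epimers | CC(C)C[C@H](c1c(OC)cc(OC)cc1OC)C1C(=O)C=CCC1 | intermediate
13 | (6R)-6-methyl-6-[(1R)-3-methyl-1-(2,4,6-trimethoxyphenyl)butyl]cyclohex-2-en-1-one | CC(C)C[C@H](c1c(OC)cc(OC)cc1OC)[C@]1(C)C(=O)C=CCC1 | intermediate
14 | dimethyl malonate | COC(=O)CC(=O)OC | starting material
15 | dimethyl 2-[(1S,4R)-4-methyl-4-[(1R)-3-methyl-1-(2,4,6-trimethoxyphenyl)butyl]-3-oxocyclohexyl]propanedioate | CC(C)C[C@H](c1c(OC)cc(OC)cc1OC)[C@]1(C)C(=O)C[C@@H](C(C(=O)OC)C(=O)OC)CC1 | intermediate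
16 | dimethyl 2-[(1S,4R)-4-methyl-4-[(1R)-3-methyl-1-(2,4,6-trimethoxyphenyl)butyl]-3-oxocyclohexyl]-2-[(3S)-3-(tosyloxy)butyl]propanedioate | CC(C)C[C@H](c1c(OC)cc(OC)cc1OC)[C@]1(C)C(=O)C[C@@H](C(CC[C@H](C)OS(=O)(=O)c2ccc(C)cc2)(C(=O)OC)C(=O)OC)CC1 | intermediate
17 | dimethyl (4R,4aS,6R,8aS)-4,6-dimethyl-6-[(1R)-3-methyl-1-(2,4,6-trimethoxyphenyl)butyl]-5-oxooctahydronaphthalene-1,1(2H)-dicarboxylate | CC(C)C[C@H](c1c(OC)cc(OC)cc1OC)[C@]1(C)C(=O)[C@H]2[C@H](C)CCC(C(=O)OC)(C(=O)OC)[C@H]2CC1 | intermediate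
18 | dimethyl (4R,6R,8aS)-4,6-dimethyl-6-[(1S)-3-methyl-1-(2,4,6-trimethoxyphenyl)butyl]-5-{[(trifluoromethyl)sulfonyl]oxy}-3,4,6,7,8,8a-hexahydronaphthalene-1,1(2H)-dicarboxylate | CC(C)C[C@H](c1c(OC)cc(OC)cc1OC)[C@]1(C)C(OS(=O)(=O)C(F)(F)F)=C2[C@H](C)CCC(C(=O)OC)(C(=O)OC)[C@H]2CC1 | intermediate
19 | dimethyl (4R,6S,8aS)-4,6-dimethyl-6-[(1S)-3-methyl-1-(2,4,6-trimethoxyphenyl)butyl]-3,4,6,7,8,8a-hexahydronaphthalene-1,1(2H)-dicarboxylate | CC(C)C[C@H](c1c(OC)cc(OC)cc1OC)[C@]1(C)C=C2[C@H](C)CCC(C(=O)OC)(C(=O)OC)[C@H]2CC1 | intermediate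
20 | methyl (4R,6S,8aR)-4,6-dimethyl-6-[(1S)-3-methyl-1-(2,4,6-trimethoxyphenyl)butyl]-1,2,3,4,6,7,8,8a-octahydronaphthalene-1-carboxylate, both C1 epimers | CC(C)C[C@H](c1c(OC)cc(OC)cc1OC)[C@]1(C)C=C2[C@H](C)CCC(C(=O)OC)[C@H]2CC1 | intermediate
21 | methyl (1S,4R,6S,8aR)-4,6-dimethyl-6-[(1S)-3-methyl-1-(2,4,6-trimethoxyphenyl)butyl]-1,2,3,4,6,7,8,8a-octahydronaphthalene-1-carboxylate | CC(C)C[C@H](c1c(OC)cc(OC)cc1OC)[C@]1(C)C=C2[C@H](C)CC[C@H](C(=O)OC)[C@H]2CC1 | intermediate
22 | 2-[(1S,4R,6S,8aR)-4,6-dimethyl-6-[(1S)-3-methyl-1-(2,4,6-trimethoxyphenyl)butyl]-1,2,3,4,6,7,8,8a-octahydronaphthalen-1-yl]propan-2-ol | CC(C)C[C@H](c1c(OC)cc(OC)cc1OC)[C@]1(C)C=C2[C@H](C)CC[C@H](C(C)(C)O)[C@H]2CC1 | intermediate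
23 | dilithium salt of the mono-DMF adduct of 22 (lithium tertiary alkoxide; aryl C3 bears CH(OLi)NMe2) | CC(C)C[C@H](c1c(OC)c(C(O[Li])N(C)C)c(OC)cc1OC)[C@]1(C)C=C2[C@H](C)CC[C@H](C(C)(C)O[Li])[C@H]2CC1 | intermediate
24 | 5-[(1S)-1-[(2S,4aR,5S,8R)-5-(2-hydroxypropan-2-yl)-2,8-dimethyl-2,3,4,4a,5,6,7,8-octahydronaphthalen-2-yl]-3-methylbutyl]-2,4,6-trimethoxybenzene-1,3-dicarbaldehyde | CC(C)C[C@H](c1c(OC)c(C=O)c(OC)c(C=O)c1OC)[C@]1(C)C=C2[C@H](C)CC[C@H](C(C)(C)O)[C@H]2CC1 | intermediate
25 | 5-[(1S)-1-[(2S,4aR,5S,8R)-5-(2-hydroxypropan-2-yl)-2,8-dimethyl-2,3,4,4a,5,6,7,8-octahydronaphthalen-2-yl]-3-methylbutyl]-2,4,6-trihydroxybenzene-1,3-dicarbaldehyde | CC(C)C[C@H](c1c(O)c(C=O)c(O)c(C=O)c1O)[C@]1(C)C=C2[C@H](C)CC[C@H](C(C)(C)O)[C@H]2CC1 | target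

**Count**

Total steps: 15. Longest linear sequence: 14 steps (steps 1–4 and 6–15); step 5 is a one-step side branch.

**Steps most likely to fail, with fallbacks**

Step 9. The C4a enolate may fragment by retro-Michael loss of the malonate, or the base may eliminate the secondary tosylate, faster than ring B closes. The fallback removes the malonate from the design; it sets out from 13 and comes back at 20. Acidic methanolysis of commercial (S)-6-methyltetrahydropyran-2-one would give methyl (5S)-5-hydroxyhexanoate F1, which is tosylated to methyl (5S)-5-(tosyloxy)hexanoate F2 and converted with LiN(iPr)2 and t-BuMe2SiCl into its ketene silyl acetal F3. A Mukaiyama–Michael addition of F3 to 13, promoted by t-BuMe2SiOTf and relying on the same substrate bias at C8a, should give the silyl enol ether adduct F4. Fluoride (Bu4NF) then releases the C4a enolate, which has only a simple ester carbon at the beta position and so cannot fragment, and which should close ring B by the same SN2 inversion to the cis-fused keto ester F5. Triflation as in step 10 gives the enol triflate F6, and the palladium/formate reduction of step 11 leads to 20, which is equilibrated as in step 12.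

Step 8. Addition to the hindered enone may be slow and the malonate may not discriminate well between the two faces at C8a. The fallback replaces the base-mediated bimetallic catalysis by Lewis-acid activation of the enone; it sets out from 13 and 14 and comes back at 15. Dimethyl malonate is silylated (NaH, Me3SiCl) to methyl 3-methoxy-3-(trimethylsilyloxy)prop-2-enoate F7, which should add to 13 in a Mukaiyama–Michael reaction under Me3SiOTf catalysis at −78 °C, anti to the bulky C6 substituent, to give the trimethylsilyl enol ether F8; mild aqueous acid hydrolyses F8 to 15.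

Step 14. The second metalation may stall, or n-BuLi may attack the aminoalkoxide that masks the first formyl group, leaving mono-formylated material. The fallback switches from directed metalation to electrophilic formylation; it sets out from 22 and comes back at 24. The tertiary alcohol is protected (Et3SiOTf, 2,6-lutidine) as the triethylsilyl ether F9. Rieche formylation (Cl2CHOMe, TiCl4, CH2Cl2, −78 °C) of the very electron-rich ring should then give the dialdehyde silyl ether F10. HF·pyridine removes the silyl group to give 24.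

**Further compounds**

F1 | step 9 | methyl (5S)-5-hydroxyhexanoate | COC(=O)CCC[C@H](C)O
F2 | step 9 | methyl (5S)-5-(tosyloxy)hexanoate | COC(=O)CCC[C@H](C)OS(=O)(=O)c1ccc(C)cc1
F3 | step 9 | tert-butyldimethylsilyl ketene acetal of F2 | COC(O[Si](C)(C)C(C)(C)C)=CCC[C@H](C)OS(=O)(=O)c1ccc(C)cc1
F4 | step 9 | Mukaiyama–Michael adduct of F3 and 13 (C5 tert-butyldimethylsilyl enol ether, C1 epimers) | CC(C)C[C@H](c1c(OC)cc(OC)cc1OC)[C@]1(C)C(O[Si](C)(C)C(C)(C)C)=C[C@@H](C(CC[C@H](C)OS(=O)(=O)c2ccc(C)cc2)C(=O)OC)CC1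
F5 | step 9 | methyl 4,6-dimethyl-6-[3-methyl-1-(2,4,6-trimethoxyphenyl)butyl]-5-oxodecahydronaphthalene-1-carboxylate (cis-fused, C1 epimers) | CC(C)C[C@H](c1c(OC)cc(OC)cc1OC)[C@]1(C)C(=O)[C@H]2[C@H](C)CCC(C(=O)OC)[C@H]2CC1
F6 | step 9 | C5 enol triflate of F5 | CC(C)C[C@H](c1c(OC)cc(OC)cc1OC)[C@]1(C)C(OS(=O)(=O)C(F)(F)F)=C2[C@H](C)CCC(C(=O)OC)[C@H]2CC1
F7 | step 8 | methyl 3-methoxy-3-(trimethylsilyloxy)prop-2-enoate | COC(=O)C=C(OC)O[Si](C)(C)C
F8 | step 8 | trimethylsilyl enol ether of 15 | CC(C)C[C@H](c1c(OC)cc(OC)cc1OC)[C@]1(C)C(O[Si](C)(C)C)=C[C@@H](C(C(=O)OC)C(=O)OC)CC1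
F9 | step 14 | triethylsilyl ether of 22 | CC(C)C[C@H](c1c(OC)cc(OC)cc1OC)[C@]1(C)C=C2[C@H](C)CC[C@H](C(C)(C)O[Si](CC)(CC)CC)[C@H]2CC1
F10 | step 14 | triethylsilyl ether of 24 | CC(C)C[C@H](c1c(OC)c(C=O)c(OC)c(C=O)c1OC)[C@]1(C)C=C2[C@H](C)CC[C@H](C(C)(C)O[Si](CC)(CC)CC)[C@H]2CC1
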